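## The problem

The target is a germacranolide. A ten-membered carbocycle (C1–C10) is fused across C6–C7 to a five-membered α-methylene lactone (O6–C12, C11=C13). The ring carries a trans C1–C10 epoxide whose quaternary carbon C10 bears the acetoxymethyl group C14, a ring-cis C4=C5 alkene with the free hydroxymethyl C15 on C4, and a methacrylate on C8. Five stereocentres must be set. C1 and C10 are remote from C6–C8 in any open-chain precursor and need a reagent-controlled epoxidation. C7 and C8 are neighbours that one aldol event can set together, and C6 can then be steered by C7. The ten-membered ring must be closed in the presence of an epoxide, an alkene of fixed geometry and three oxygens (C8, C14, C15) that have to be told apart. The fragile groups are: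

- the epoxide (acid; an alkoxide at C14 would make it migrate);
- the methylene lactone and the methacrylate (Michael acceptors for thiolates, amines and hydrides);
- the two esters (no hydride or strong base once they are in place);
- the 6,12-lactone, which can shift to O8 when that oxygen is free under base.

The enabling feature is that C6 is at once a member of the ten-membered ring, the neighbour of the sp2 carbon C5 and the alkoxy carbon of the lactone, with the acyl carbon C12 four atoms away (O6–C6–C7–C11–C12). Adding a C5 alkenyl metal to a C6 aldehyde therefore makes the ring bond and, in the same event, the alkoxide that closes the lactone.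

## Retrosynthesis

**Acyl groups and C15 (39 ⇐ 38 ⇐ 37 ⇐ 36 ⇐ 35).** The methacrylate, the acetate and the free C15 hydroxyl cannot pass through enolate, thiolate or hydride chemistry, so they are cut first. This leads to methylene lactone 35, which carries triethylsilyl (TES) ethers on O8 and O14 and a tert-butyldiphenylsilyl (TBDPS) ether on O15. Using the same labile group on O8 and O14 lets one operation free both (36). The primary C14 hydroxyl is then acetylated ahead of the ring secondary C8 hydroxyl (37), O8 is methacrylated (38), and buffered fluoride removes the TBDPS group last. This costs one step less than a separate ether on O14, and the forward steps must only be mild acylations and fluoride cleavages.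

**C11=C13 (35 ⇐ 33 ⇐ 31).** The exocyclic methylene is cut next, since a Michael acceptor would not survive the thiolate, hydride and chromium steps before it. Saturated lactone 31 has a single acidic position, C11, so a Mannich reaction and elimination through 33 is the standard return.

**C5–C6 and O6–C12 (31 ⇐ 28, the key cut).** Both ring-fusion bonds at C6 are cut together, giving the open-chain iodoalkene aldehyde ester 28.

- The neighbouring C6–C7 cut (allylmetal addition) would have to create C6 and C7 in the ring-closing event.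
- Cuts at C1–C2, C2–C3 or C8–C9 join two sp3 carbons and have no comparably mild ring-closing reaction.
- Cutting C5–C6 keeps the alkene geometry in a stable alkenyl iodide, leaves C7 and C8 to be set beforehand in an open chain, and needs only a near-neutral chromium reagent that tolerates epoxide, ester and silyl ethers.
- The precursor is much simpler: no rings except the epoxide, and one stereocentre fewer.
- The forward reaction must close a ten-membered ring against intermolecular coupling and must attack the C6 aldehyde on the face dictated by C7.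

**C6 oxidation level and C7–C8 (28 ⇐ 27 ⇐ 26 ⇐ 25 ⇐ 19 + 22).** The aldehyde at C6 beside a C12 ester cannot be reached through the C6 alcohol, which would lactonise onto C12. It is therefore taken from thioester 27 by partial reduction, and 27 from imide 26 by thiolate exchange. The syn relation of the C7 branch and O8 maps onto an Evans syn-aldol of succinate imide 22 with aldehyde 19, giving 25 (silylated to 26). An aldol is preferred to an alkylation of a β-hydroxy ester dianion, which would give the anti isomer. The forward step must cope with a β,γ-epoxy aldehyde and with a hydroxy ester that can lactonise.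

**Epoxide and C8 aldehyde (19 ⇐ 18 ⇐ 17 ⇐ 16 ⇐ 15).** The aldehyde carbon C8 is taken from the terminal alkene of an allyl group by dihydroxylation and glycol cleavage (17 → 18 → 19). These neutral operations leave the electron-poor iodoalkene alone. The epoxide is cut back to the Z allylic alcohol 15. A Sharpless epoxidation on C14–OH sets C1 and C10 by reagent control, before any other stereocentre exists.

**C1=C10 (15 ⇐ 14 ⇐ 8 + 12).** The trisubstituted alkene must have C14 cis to C2. A Still–Gennari olefination of aldehyde 8 with the allyl-substituted phosphonate 12 gives that geometry in ester 14, where the ester carbon is C14 and the allyl group supplies C9 and C8. A Wittig reaction on a C10 ketone would give no such control.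

**Iodoalkene and small fragments (8 ⇐ 7 ⇐ 2 + 3; 12 ⇐ 9 + 10; 22 ⇐ 20 + 21; 2 ⇐ 1).** The C3–C4 bond and the C5–I bond are cut together: syn-carbocupration of propargyl silyl ether 2 with the copper reagent from bromo acetal 3, then iodination, gives 7 with iodine cis to the new chain. Acetal hydrolysis gives 8. Phosphonate 12 comes from phosphonoacetate 9 and allyl bromide 10; imide 22 from oxazolidinone 20 and acid chloride 21; 2 from propargyl alcohol 1.

## Roads not taken

**Alternative 1:** The ten-membered ring would be released from a six–six bicycle by breaking the transannular C1–C6 bond. A C6 potassium alkoxide (KH, 18-crown-6) pushes into that bond, anti to the C10–O bond of a spiro-epoxide, and gives dienone A1.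
- Merits: the ring is opened, not closed, so there is no dilution problem, and the C1=C10 geometry follows from the fragmentation. In the ring-forming event itself this road is better than the chosen one.
- Weak points: A1 still needs the C6 ketone reduced with control on a flexible ring, C12 raised by two oxidation levels before a lactone can form, and the epoxide put on late. Its enone with an enolisable C7 is exposed to strong base, and a bicycle carrying the C4=C5 alkene, the C8 oxygen and a defined spiro-epoxide is itself a long synthesis.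
- Comparison: the chosen plan sets against this a ring closure that already contains the epoxide, C7, C8 and the lactone oxidation level, so 31 is six steps from the target.

**Alternative 2:** The cut is C7–C11 together with the lactone, on a ring that already exists. A C6 phosphonoacetate carbanion opens a C7,C8 cyclic sulfate at C7 with inversion, formaldehyde then gives the methylene lactone, and the product is A2.
- Merits: C6, C7 and C8 come from a sugar, and the methylene lactone and the free C8 hydroxyl appear in one flask. That end game is shorter than the chosen one, which needs a Mannich sequence and a desilylation.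
- Weak points: the step does not make the ten-membered ring, so a macrocycle with three contiguous oxygens must first be built by another closure. The carbanion must reach C7 from the rear inside a medium ring and must not attack C8, the C6 ester is allylic, and A2 still lacks the epoxide, which would have to be placed late among three alkenes.
- Comparison: the chosen plan answers the ring question directly and has the epoxide in place early.

**Alternative 3:** The cut is C9–C10. SmI2 reduces a C9 bromide beside a C8 ketone to a samarium enolate, which adds to a C10 ketone and gives hydroxy ketone A3.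
- Merits: samarium chelates both carbonyls, so such closures of medium rings are dependable and often need less dilution. As a ring closure this is probably the safer reaction.
- Weak points: A3 is far from the target. The C8 ketone must be reduced with control, the C10 hydroxyl and the C1 oxygen must be turned into the epoxide with inversion at C1, the lactone is not yet formed, C12 is at the alcohol level, and five protecting groups must be handled. A β-hydroxy ketone in the ring can also reopen by retro-aldol.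
- Comparison: the chosen plan accepts a harder ring closure in exchange for a much shorter path after it.

Key step: step 16

## Route

Remark: germacrane numbering is used for all intermediates. Because C15 carries oxygen, the ring-cis C4=C5 alkene and the iodoalkene with iodine cis to C3 are both E by the sequence rule. In the lactones, the descriptor at C7 reads S while O8 carries silicon and R otherwise, with no change in shape.

Step 1
Reactants: 1 prop-2-yn-1-ol (propargyl alcohol)
Product: 2 tert-butyl(diphenyl)(prop-2-yn-1-yloxy)silane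
Conditions: TBDPSCl, imidazole, CH2Cl2, 0 °C → rt
Reagents that add atoms: tert-butyl(chloro)diphenylsilane, CC(C)(C)[Si](Cl)(c1ccccc1)c1ccccc1
Why: Standard silylation of a primary alcohol; the bulky, weakly donating silyl ether later keeps the propargylic oxygen from directing copper and lasts to the final step.

Step 2
Reactants: 3 2-(2-bromoethyl)-1,3-dioxolane; 2 tert-butyl(diphenyl)(prop-2-yn-1-yloxy)silane
Product: 7 tert-butyl({(2E)-2-[2-(1,3-dioxolan-2-yl)ethyl]-3-iodoprop-2-en-1-yl}oxy)diphenylsilane, via Grignard reagent 4 (not isolated), via alkylcopper 5 (not isolated), via alkenylcopper 6 (not isolated)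
Conditions: 3, Mg, THF, 25 °C; CuBr·SMe2, THF–Et2O, −40 °C; 2, −25 °C; I2, −40 → 0 °C
Reagents that add atoms: iodine, II
Why: Syn-carbocupration of a terminal alkyne puts the alkyl group on the inner carbon (C4) and copper on the terminal carbon (C5) cis to it, and iodinolysis of the C–Cu bond goes with retention, so iodine ends cis to the C3 chain. A silyl ether is a poor donor and THF competes for copper, which disfavours the oxygen-directed regioisomer that would eliminate to an allene.

Step 3
Reactants: 7 tert-butyl({(2E)-2-[2-(1,3-dioxolan-2-yl)ethyl]-3-iodoprop-2-en-1-yl}oxy)diphenylsilane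
Product: 8 (4E)-4-{[tert-butyl(diphenyl)silyl]oxymethyl}-5-iodopent-4-enal
Conditions: 2 M aq. HCl, THF, rt
Reagents that add atoms: water, O
Why: Acid hydrolysis of the dioxolane to the C1 aldehyde; the TBDPS ether and the iodoalkene are stable to dilute aqueous acid.

Step 4
Reactants: 9 methyl 2-[bis(2,2,2-trifluoroethoxy)phosphoryl]acetate; 10 3-bromoprop-1-ene (allyl bromide)
Product: 12 methyl 2-[bis(2,2,2-trifluoroethoxy)phosphoryl]pent-4-enoate (racemic), via sodium phosphonoacetate 11 (not isolated)
Conditions: NaH, THF, 0 °C; 10, 0 °C → rt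
Reagents that add atoms: none
Why: C-Alkylation of a stabilised phosphonoacetate carbanion by a reactive allylic halide; a slight excess of 9 holds back dialkylation.

Step 5
Reactants: 8 (4E)-4-{[tert-butyl(diphenyl)silyl]oxymethyl}-5-iodopent-4-enal; 12 methyl 2-[bis(2,2,2-trifluoroethoxy)phosphoryl]pent-4-enoate
Product: 14 methyl (2Z,6E)-6-{[tert-butyl(diphenyl)silyl]oxymethyl}-7-iodo-2-(prop-2-en-1-yl)hepta-2,6-dienoate, via potassium phosphonate carbanion 13 (not isolated)
Conditions: KN(SiMe3)2, 18-crown-6, THF, −78 °C; 8, −78 °C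
Reagents that add atoms: none
Why: Still–Gennari olefination: with the electron-poor trifluoroethyl phosphonate and a free potassium ion, elimination outruns equilibration of the adducts, so the ester (C14) ends cis to the aldehyde-derived chain (C2). This Z geometry is what the trans epoxide needs.

Step 6
Reactants: 14 methyl (2Z,6E)-6-{[tert-butyl(diphenyl)silyl]oxymethyl}-7-iodo-2-(prop-2-en-1-yl)hepta-2,6-dienoate
Product: 15 (2Z,6E)-6-{[tert-butyl(diphenyl)silyl]oxymethyl}-7-iodo-2-(prop-2-en-1-yl)hepta-2,6-dien-1-ol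
Conditions: i-Bu2AlH (2.2 equiv), CH2Cl2, −78 °C; aq. KNaC4H4O6 (potassium sodium tartrate)
Reagents that add atoms: none
Why: 1,2-Reduction of a conjugated ester to the allylic alcohol; the iodoalkene, the terminal alkene and the silyl ether are inert to the aluminium hydride at −78 °C.

Step 7
Reactants: 15 (2Z,6E)-6-{[tert-butyl(diphenyl)silyl]oxymethyl}-7-iodo-2-(prop-2-en-1-yl)hepta-2,6-dien-1-ol
Product: 16 [(2S,3R)-3-[(3E)-3-{[tert-butyl(diphenyl)silyl]oxymethyl}-4-iodobut-3-en-1-yl]-2-(prop-2-en-1-yl)oxiran-2-yl]methanol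
Conditions: Ti(OiPr)4 (0.2 equiv), L-(+)-diethyl tartrate (0.24 equiv), t-BuOOH, 4 Å MS, CH2Cl2, −20 °C
Reagents that add atoms: tert-butyl hydroperoxide, CC(C)(C)OO
Why: Sharpless asymmetric epoxidation: only the alkene of the titanium-bound allylic alcohol reacts, and the L-(+)-tartrate delivers oxygen to the face that gives C10 (S) and C1 (R). Syn addition turns the Z alkene into the epoxide with C2 and C9 trans.

Step 8
Reactants: 16 [(2S,3R)-3-[(3E)-3-{[tert-butyl(diphenyl)silyl]oxymethyl}-4-iodobut-3-en-1-yl]-2-(prop-2-en-1-yl)oxiran-2-yl]methanol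
Product: 17 {(2S,3R)-3-[(3E)-3-{[tert-butyl(diphenyl)silyl]oxymethyl}-4-iodobut-3-en-1-yl]-2-(prop-2-en-1-yl)oxiran-2-yl}methyl triethylsilyl ether
Conditions: TESCl, imidazole, CH2Cl2, 0 °C
Reagents that add atoms: chlorotriethylsilane, CC[Si](Cl)(CC)CC
Why: Silylation under buffered conditions forms no free alkoxide, so the 2,3-epoxy alcohol cannot undergo Payne rearrangement; this TES ether is later removed together with the one on O8.

Step 9
Reactants: 17 {(2S,3R)-3-[(3E)-3-{[tert-butyl(diphenyl)silyl]oxymethyl}-4-iodobut-3-en-1-yl]-2-(prop-2-en-1-yl)oxiran-2-yl}methyl triethylsilyl ether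
Product: 18 3-{(2S,3R)-3-[(3E)-3-{[tert-butyl(diphenyl)silyl]oxymethyl}-4-iodobut-3-en-1-yl]-2-[(triethylsilyloxy)methyl]oxiran-2-yl}propane-1,2-diol (both C2 epimers of the diol)
Conditions: OsO4 (2 mol %), N-methylmorpholine N-oxide, acetone–H2O, rt
Reagents that add atoms: N-methylmorpholine N-oxide, C[N+]1([O-])CCOCC1; water, O
Why: Catalytic dihydroxylation takes the monosubstituted terminal alkene; the iodoalkene is electron-poor and hindered and is left alone. The new carbinol centre is lost in the next step.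

Step 10
Reactants: 18 3-{(2S,3R)-3-[(3E)-3-{[tert-butyl(diphenyl)silyl]oxymethyl}-4-iodobut-3-en-1-yl]-2-[(triethylsilyloxy)methyl]oxiran-2-yl}propane-1,2-diol
Product: 19 {(2S,3R)-3-[(3E)-3-{[tert-butyl(diphenyl)silyl]oxymethyl}-4-iodobut-3-en-1-yl]-2-[(triethylsilyloxy)methyl]oxiran-2-yl}acetaldehyde
Conditions: NaIO4, THF–pH 7 buffer, 0 °C
Reagents that add atoms: none
Why: Periodate glycol cleavage under neutral conditions gives the C8 aldehyde. The β,γ-epoxy aldehyde is used at once without chromatography, because base or silica gel could open the epoxide through the enol.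

Step 11
Reactants: 20 (4R)-4-benzyl-1,3-oxazolidin-2-one; 21 methyl 4-chloro-4-oxobutanoate
Product: 22 methyl 4-[(4R)-4-benzyl-2-oxo-1,3-oxazolidin-3-yl]-4-oxobutanoate
Conditions: Et3N, DMAP (cat.), CH2Cl2, 0 °C → rt
Reagents that add atoms: none
Why: N-Acylation of the oxazolidinone by an acid chloride under amine and DMAP catalysis gives the succinate imide.

Step 12
Reactants: 22 methyl 4-[(4R)-4-benzyl-2-oxo-1,3-oxazolidin-3-yl]-4-oxobutanoate; 19 {(2S,3R)-3-[(3E)-3-{[tert-butyl(diphenyl)silyl]oxymethyl}-4-iodobut-3-en-1-yl]-2-[(triethylsilyloxy)methyl]oxiran-2-yl}acetaldehyde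
Product: 25 methyl (3R,4S)-3-{[(4R)-4-benzyl-2-oxo-1,3-oxazolidin-3-yl]carbonyl}-4-hydroxy-5-{(2S,3R)-3-[(3E)-3-{[tert-butyl(diphenyl)silyl]oxymethyl}-4-iodobut-3-en-1-yl]-2-[(triethylsilyloxy)methyl]oxiran-2-yl}pentanoate, via boron enolate 23 (not isolated), via boron aldolate 24 (not isolated)
Conditions: Bu2BOTf (1.15 equiv), i-Pr2NEt (1.1 equiv), CH2Cl2, −78 → 0 °C; 19, −78 → −20 °C; pH 7 buffer, MeOH, H2O2, 0 °C
Reagents that add atoms: none
Why: Evans syn-aldol: the Z boron enolate reacts through a chair Zimmerman–Traxler transition state on the face away from the benzyl group of the (R)-auxiliary, which sets C7 (R) and C8 (S) together regardless of the remote epoxide. The amine is kept below the boron triflate so that no free base can enolise 19, and the crude adduct is silylated directly so that O8 cannot close on the C12 ester.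

Step 13
Reactants: 25 methyl (3R,4S)-3-{[(4R)-4-benzyl-2-oxo-1,3-oxazolidin-3-yl]carbonyl}-4-hydroxy-5-{(2S,3R)-3-[(3E)-3-{[tert-butyl(diphenyl)silyl]oxymethyl}-4-iodobut-3-en-1-yl]-2-[(triethylsilyloxy)methyl]oxiran-2-yl}pentanoate
Product: 26 methyl (3R,4S)-3-{[(4R)-4-benzyl-2-oxo-1,3-oxazolidin-3-yl]carbonyl}-5-{(2S,3R)-3-[(3E)-3-{[tert-butyl(diphenyl)silyl]oxymethyl}-4-iodobut-3-en-1-yl]-2-[(triethylsilyloxy)methyl]oxiran-2-yl}-4-(triethylsilyloxy)pentanoate
Conditions: TESOTf, 2,6-lutidine, CH2Cl2, −78 °C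
Reagents that add atoms: triethylsilyl trifluoromethanesulfonate, CC[Si](CC)(CC)OS(=O)(=O)C(F)(F)F
Why: Fast low-temperature silylation of the secondary alcohol; it blocks lactonisation toward C12 and retro-aldol cleavage in the basic step that follows.

Step 14
Reactants: 26 methyl (3R,4S)-3-{[(4R)-4-benzyl-2-oxo-1,3-oxazolidin-3-yl]carbonyl}-5-{(2S,3R)-3-[(3E)-3-{[tert-butyl(diphenyl)silyl]oxymethyl}-4-iodobut-3-en-1-yl]-2-[(triethylsilyloxy)methyl]oxiran-2-yl}-4-(triethylsilyloxy)pentanoate
Product: 27 methyl (3R,4S)-5-{(2S,3R)-3-[(3E)-3-{[tert-butyl(diphenyl)silyl]oxymethyl}-4-iodobut-3-en-1-yl]-2-[(triethylsilyloxy)methyl]oxiran-2-yl}-3-[(ethylsulfanyl)carbonyl]-4-(triethylsilyloxy)pentanoate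
Conditions: EtSH, n-BuLi, THF, −78 → 0 °C
Reagents that add atoms: ethanethiol, CCS
Why: Lithium ethanethiolate attacks the exocyclic imide carbonyl and releases the auxiliary; the methyl ester stays, because exchanging an ester for a thioester is uphill.

Step 15
Reactants: 27 methyl (3R,4S)-5-{(2S,3R)-3-[(3E)-3-{[tert-butyl(diphenyl)silyl]oxymethyl}-4-iodobut-3-en-1-yl]-2-[(triethylsilyloxy)methyl]oxiran-2-yl}-3-[(ethylsulfanyl)carbonyl]-4-(triethylsilyloxy)pentanoate
Product: 28 methyl (3R,4S)-5-{(2S,3R)-3-[(3E)-3-{[tert-butyl(diphenyl)silyl]oxymethyl}-4-iodobut-3-en-1-yl]-2-[(triethylsilyloxy)methyl]oxiran-2-yl}-3-formyl-4-(triethylsilyloxy)pentanoate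
Conditions: i-Bu2AlH (1.1 equiv), CH2Cl2, −78 °C; aq. KNaC4H4O6 (potassium sodium tartrate)
Reagents that add atoms: none
Why: Partial reduction of a thioester: its carbonyl is more electrophilic than that of the ester, and the aluminium hemithioacetal is stable at −78 °C. The aldehyde appears only on work-up, so the C6 alcohol, which would lactonise onto C12, is never formed.

Step 16
Reactants: 28 methyl (3R,4S)-5-{(2S,3R)-3-[(3E)-3-{[tert-butyl(diphenyl)silyl]oxymethyl}-4-iodobut-3-en-1-yl]-2-[(triethylsilyloxy)methyl]oxiran-2-yl}-3-formyl-4-(triethylsilyloxy)pentanoate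
Product: 31 (1R,4E,6R,7S,8S,10S)-15-(tert-butyldiphenylsilyloxy)-1,10-epoxy-8,14-bis(triethylsilyloxy)germacr-4-en-12,6-olide, via alkenylchromium species 29 (not isolated), via chromium alkoxide 30 (not isolated)
Conditions: CrCl2 (8 equiv), NiCl2 (2 mol % of CrCl2), degassed DMSO, 3 mM, syringe-pump addition, rt; aq. NH4Cl
Reagents that add atoms: none
Why: CrCl2 reduces NiCl2 to zerovalent nickel, which inserts into the C5–I bond with retention of alkene geometry; transfer to trivalent chromium gives alkenylchromium 29, which adds to the C6 aldehyde (an intramolecular Nozaki–Hiyama–Kishi reaction, the closest known type being alkenyl iodide–aldehyde closures of medium rings). The carbocycle closes in a 10-exo-trig mode at the carbonyl carbon, helped by the ring-cis C4=C5 alkene and the trans epoxide, which already fold C5 toward C6. Chromium alkoxide 30 then attacks the C12 methyl ester four atoms away in a 5-exo-trig acyl substitution and expels methoxide, so the lactone closes in the same flask (brief contact with silica gel finishes it if some hydroxy ester survives the quench). The new C6 centre is controlled by C7: in the Felkin–Anh arrangement the C8 branch stands anti to the incoming alkenyl group and the CH2CO2Me arm lies beside the carbonyl oxygen, which places O6 and C11 syn along the C5–C8 backbone and so gives the trans-fused lactone (6R). The step needs ring closure to beat intermolecular coupling, which slow addition at about 3 mM secures, and it needs selectivity for the aldehyde, which the low basicity and nucleophilicity of organochromium reagents secure: ester, epoxide and silyl ethers are left alone and C7 is not epimerised.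

Step 17
Reactants: 31 (1R,4E,6R,7S,8S,10S)-15-(tert-butyldiphenylsilyloxy)-1,10-epoxy-8,14-bis(triethylsilyloxy)germacr-4-en-12,6-olide
Product: 33 (1R,4E,6R,7S,8S,10S)-15-(tert-butyldiphenylsilyloxy)-13-(dimethylamino)-1,10-epoxy-8,14-bis(triethylsilyloxy)germacr-4-en-12,6-olide (C11 epimers), via lithium enolate 32 (not isolated)
Conditions: LiN(i-Pr)2, THF, −78 °C; Me2N=CH2+ I−, −78 → 0 °C
Reagents that add atoms: N,N-dimethylmethyleneiminium iodide, C=[N+](C)C.[I-]
Why: Mannich reaction of the lactone enolate with Eschenmoser's salt; C11 is the only acidic position, no leaving group sits on C7, and the configuration of the new C11 centre does not matter.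

Step 18
Reactants: 33 (1R,4E,6R,7S,8S,10S)-15-(tert-butyldiphenylsilyloxy)-13-(dimethylamino)-1,10-epoxy-8,14-bis(triethylsilyloxy)germacr-4-en-12,6-olide
Product: 35 (1R,4E,6R,7S,8S,10S)-15-(tert-butyldiphenylsilyloxy)-1,10-epoxy-8,14-bis(triethylsilyloxy)germacra-4,11(13)-dien-12,6-olide, via ammonium iodide 34 (not isolated)
Conditions: MeI, MeOH, rt; aq. NaHCO3, CH2Cl2, rt
Reagents that add atoms: none
Why: Quaternisation of the amine followed by E1cB loss of trimethylamine under weak base gives the exocyclic C11=C13 alkene.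

Step 19
Reactants: 35 (1R,4E,6R,7S,8S,10S)-15-(tert-butyldiphenylsilyloxy)-1,10-epoxy-8,14-bis(triethylsilyloxy)germacra-4,11(13)-dien-12,6-olide
Product: 36 (1R,4E,6R,7R,8S,10S)-15-(tert-butyldiphenylsilyloxy)-1,10-epoxy-8,14-dihydroxygermacra-4,11(13)-dien-12,6-olide
Conditions: HF·pyridine, pyridine, THF, 0 °C → rt
Reagents that add atoms: none
Why: Buffered HF cleaves the two TES ethers far faster than the TBDPS ether; fluoride does not add to the methylene lactone and the buffered medium spares the epoxide and avoids the base that would shift the lactone to O8.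

Step 20
Reactants: 36 (1R,4E,6R,7R,8S,10S)-15-(tert-butyldiphenylsilyloxy)-1,10-epoxy-8,14-dihydroxygermacra-4,11(13)-dien-12,6-olide
Product: 37 (1R,4E,6R,7R,8S,10S)-14-acetoxy-15-(tert-butyldiphenylsilyloxy)-1,10-epoxy-8-hydroxygermacra-4,11(13)-dien-12,6-olide
Conditions: AcCl (1.1 equiv), 2,4,6-collidine, CH2Cl2, −78 °C
Reagents that add atoms: acetyl chloride, CC(Cl)=O
Why: Kinetic acetylation with a weak hindered base: the primary C14 hydroxyl reacts well before the secondary C8 hydroxyl on the ring.

Step 21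
Reactants: 37 (1R,4E,6R,7R,8S,10S)-14-acetoxy-15-(tert-butyldiphenylsilyloxy)-1,10-epoxy-8-hydroxygermacra-4,11(13)-dien-12,6-olide
Product: 38 (1R,4E,6R,7R,8S,10S)-14-acetoxy-15-(tert-butyldiphenylsilyloxy)-1,10-epoxy-8-(2-methylprop-2-enoyloxy)germacra-4,11(13)-dien-12,6-olide
Conditions: methacrylic anhydride, Et3N, DMAP (cat.), CH2Cl2, 0 °C → rt
Reagents that add atoms: methacrylic anhydride, C=C(C)C(=O)OC(=O)C(C)=C
Why: DMAP-catalysed acylation of the secondary alcohol, which is faster than base-induced migration of the lactone from O6 to O8.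

Step 22
Reactants: 38 (1R,4E,6R,7R,8S,10S)-14-acetoxy-15-(tert-butyldiphenylsilyloxy)-1,10-epoxy-8-(2-methylprop-2-enoyloxy)germacra-4,11(13)-dien-12,6-olide
Product: 39 (1R,4E,6R,7R,8S,10S)-14-acetoxy-1,10-epoxy-15-hydroxy-8-(2-methylprop-2-enoyloxy)germacra-4,11(13)-dien-12,6-olide (CNP0306006.2)
Conditions: Bu4NF, AcOH (1:1), THF, 0 °C → rt
Reagents that add atoms: none
Why: Fluoride buffered with acetic acid cleaves the primary allylic TBDPS ether without the alkoxide basicity that would move or cleave the acetate and methacrylate or add to the methylene lactone.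

## Compound list

1 | prop-2-yn-1-ol (propargyl alcohol) | C#CCO | starting material
2 | tert-butyl(diphenyl)(prop-2-yn-1-yloxy)silane | C#CCO[Si](c1ccccc1)(c1ccccc1)C(C)(C)C | intermediate
3 | 2-(2-bromoethyl)-1,3-dioxolane | BrCCC1OCCO1 | starting material
4 | [2-(1,3-dioxolan-2-yl)ethyl]magnesium bromide | Br[Mg]CCC1OCCO1 | intermediate (not isolated)
5 | [2-(1,3-dioxolan-2-yl)ethyl]copper (as MgBr2 complex) | [Cu]CCC1OCCO1 | intermediate (not isolated)
6 | [(1E)-2-{[tert-butyl(diphenyl)silyl]oxymethyl}-4-(1,3-dioxolan-2-yl)but-1-en-1-yl]copper | [Cu]/C=C(/CO[Si](c1ccccc1)(c1ccccc1)C(C)(C)C)CCC1OCCO1 | intermediate (not isolated)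
7 | tert-butyl({(2E)-2-[2-(1,3-dioxolan-2-yl)ethyl]-3-iodoprop-2-en-1-yl}oxy)diphenylsilane | I/C=C(/CO[Si](c1ccccc1)(c1ccccc1)C(C)(C)C)CCC1OCCO1 | intermediate
8 | (4E)-4-{[tert-butyl(diphenyl)silyl]oxymethyl}-5-iodopent-4-enal | O=CCC/C(CO[Si](c1ccccc1)(c1ccccc1)C(C)(C)C)=C\I | intermediate
9 | methyl 2-[bis(2,2,2-trifluoroethoxy)phosphoryl]acetate | COC(=O)CP(=O)(OCC(F)(F)F)OCC(F)(F)F | starting material
10 | 3-bromoprop-1-ene (allyl bromide) | C=CCBr | starting material
11 | sodium salt of 9 (phosphonoacetate carbanion) | COC(=O)[CH-]P(=O)(OCC(F)(F)F)OCC(F)(F)F.[Na+] | intermediate (not isolated)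
12 | methyl 2-[bis(2,2,2-trifluoroethoxy)phosphoryl]pent-4-enoate (racemic) | COC(=O)C(CC=C)P(=O)(OCC(F)(F)F)OCC(F)(F)F | intermediate
13 | potassium salt of 12 (phosphonate carbanion) | COC(=O)[C-](CC=C)P(=O)(OCC(F)(F)F)OCC(F)(F)F.[K+] | intermediate (not isolated)
14 | methyl (2Z,6E)-6-{[tert-butyl(diphenyl)silyl]oxymethyl}-7-iodo-2-(prop-2-en-1-yl)hepta-2,6-dienoate | COC(=O)/C(CC=C)=C\CC/C(CO[Si](c1ccccc1)(c1ccccc1)C(C)(C)C)=C\I | intermediate
15 | (2Z,6E)-6-{[tert-butyl(diphenyl)silyl]oxymethyl}-7-iodo-2-(prop-2-en-1-yl)hepta-2,6-dien-1-ol | OC/C(CC=C)=C\CC/C(CO[Si](c1ccccc1)(c1ccccc1)C(C)(C)C)=C\I | intermediate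
16 | [(2S,3R)-3-[(3E)-3-{[tert-butyl(diphenyl)silyl]oxymethyl}-4-iodobut-3-en-1-yl]-2-(prop-2-en-1-yl)oxiran-2-yl]methanol | C=CC[C@@]1(CO)O[C@@H]1CC/C(CO[Si](c1ccccc1)(c1ccccc1)C(C)(C)C)=C\I | intermediate
17 | {(2S,3R)-3-[(3E)-3-{[tert-butyl(diphenyl)silyl]oxymethyl}-4-iodobut-3-en-1-yl]-2-(prop-2-en-1-yl)oxiran-2-yl}methyl triethylsilyl ether | C=CC[C@@]1(CO[Si](CC)(CC)CC)O[C@@H]1CC/C(CO[Si](c1ccccc1)(c1ccccc1)C(C)(C)C)=C\I | intermediate
18 | 3-{(2S,3R)-3-[(3E)-3-{[tert-butyl(diphenyl)silyl]oxymethyl}-4-iodobut-3-en-1-yl]-2-[(triethylsilyloxy)methyl]oxiran-2-yl}propane-1,2-diol (both diol C2 epimers) | OCC(O)C[C@@]1(CO[Si](CC)(CC)CC)O[C@@H]1CC/C(CO[Si](c1ccccc1)(c1ccccc1)C(C)(C)C)=C\I | intermediate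
19 | {(2S,3R)-3-[(3E)-3-{[tert-butyl(diphenyl)silyl]oxymethyl}-4-iodobut-3-en-1-yl]-2-[(triethylsilyloxy)methyl]oxiran-2-yl}acetaldehyde | O=CC[C@@]1(CO[Si](CC)(CC)CC)O[C@@H]1CC/C(CO[Si](c1ccccc1)(c1ccccc1)C(C)(C)C)=C\I | intermediate
20 | (4R)-4-benzyl-1,3-oxazolidin-2-one | O=C1N[C@H](Cc2ccccc2)CO1 | starting material
21 | methyl 4-chloro-4-oxobutanoate | COC(=O)CCC(Cl)=O | starting material
22 | methyl 4-[(4R)-4-benzyl-2-oxo-1,3-oxazolidin-3-yl]-4-oxobutanoate | COC(=O)CCC(=O)N1[C@H](Cc2ccccc2)COC1=O | intermediate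
23 | (Z)-dibutylboron enolate of 22 | COC(=O)C/C=C(\OB(CCCC)CCCC)N1[C@H](Cc2ccccc2)COC1=O | intermediate (not isolated)
24 | O8-dibutylboryl aldolate of 25 | CCCCB(CCCC)O[C@@H](C[C@@]1(CO[Si](CC)(CC)CC)O[C@@H]1CC/C(CO[Si](c1ccccc1)(c1ccccc1)C(C)(C)C)=C\I)[C@@H](CC(=O)OC)C(=O)N1[C@H](Cc2ccccc2)COC1=O | intermediate (not isolated)
25 | methyl (3R,4S)-3-{[(4R)-4-benzyl-2-oxo-1,3-oxazolidin-3-yl]carbonyl}-4-hydroxy-5-{(2S,3R)-3-[(3E)-3-{[tert-butyl(diphenyl)silyl]oxymethyl}-4-iodobut-3-en-1-yl]-2-[(triethylsilyloxy)methyl]oxiran-2-yl}pentanoate | O[C@@H](C[C@@]1(CO[Si](CC)(CC)CC)O[C@@H]1CC/C(CO[Si](c1ccccc1)(c1ccccc1)C(C)(C)C)=C\I)[C@@H](CC(=O)OC)C(=O)N1[C@H](Cc2ccccc2)COC1=O | intermediate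
26 | methyl (3R,4S)-3-{[(4R)-4-benzyl-2-oxo-1,3-oxazolidin-3-yl]carbonyl}-5-{(2S,3R)-3-[(3E)-3-{[tert-butyl(diphenyl)silyl]oxymethyl}-4-iodobut-3-en-1-yl]-2-[(triethylsilyloxy)methyl]oxiran-2-yl}-4-(triethylsilyloxy)pentanoate | CC[Si](CC)(CC)O[C@@H](C[C@@]1(CO[Si](CC)(CC)CC)O[C@@H]1CC/C(CO[Si](c1ccccc1)(c1ccccc1)C(C)(C)C)=C\I)[C@@H](CC(=O)OC)C(=O)N1[C@H](Cc2ccccc2)COC1=O | intermediate
27 | methyl (3R,4S)-5-{(2S,3R)-3-[(3E)-3-{[tert-butyl(diphenyl)silyl]oxymethyl}-4-iodobut-3-en-1-yl]-2-[(triethylsilyloxy)methyl]oxiran-2-yl}-3-[(ethylsulfanyl)carbonyl]-4-(triethylsilyloxy)pentanoate | CC[Si](CC)(CC)O[C@@H](C[C@@]1(CO[Si](CC)(CC)CC)O[C@@H]1CC/C(CO[Si](c1ccccc1)(c1ccccc1)C(C)(C)C)=C\I)[C@@H](CC(=O)OC)C(=O)SCC | intermediate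
28 | methyl (3R,4S)-5-{(2S,3R)-3-[(3E)-3-{[tert-butyl(diphenyl)silyl]oxymethyl}-4-iodobut-3-en-1-yl]-2-[(triethylsilyloxy)methyl]oxiran-2-yl}-3-formyl-4-(triethylsilyloxy)pentanoate | CC[Si](CC)(CC)O[C@@H](C[C@@]1(CO[Si](CC)(CC)CC)O[C@@H]1CC/C(CO[Si](c1ccccc1)(c1ccccc1)C(C)(C)C)=C\I)[C@@H](CC(=O)OC)C=O | intermediate
29 | alkenylchromium dichloride from 28 (CrCl2 on C5 in place of iodine) | CC[Si](CC)(CC)O[C@@H](C[C@@]1(CO[Si](CC)(CC)CC)O[C@@H]1CC/C(CO[Si](c1ccccc1)(c1ccccc1)C(C)(C)C)=C\[Cr](Cl)Cl)[C@@H](CC(=O)OC)C=O | intermediate (not isolated)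
30 | chromium dichloride alkoxide of the ring-closed (6R)-hydroxy methyl ester | CC[Si](CC)(CC)O[C@H]1C[C@@]2(CO[Si](CC)(CC)CC)O[C@@H]2CC/C(CO[Si](c3ccccc3)(c3ccccc3)C(C)(C)C)=C\[C@@H](O[Cr](Cl)Cl)[C@@H]1CC(=O)OC | intermediate (not isolated)
31 | (1R,4E,6R,7S,8S,10S)-15-(tert-butyldiphenylsilyloxy)-1,10-epoxy-8,14-bis(triethylsilyloxy)germacr-4-en-12,6-olide | CC[Si](CC)(CC)O[C@H]1C[C@@]2(CO[Si](CC)(CC)CC)O[C@@H]2CC/C(CO[Si](c3ccccc3)(c3ccccc3)C(C)(C)C)=C\[C@H]2OC(=O)C[C@H]12 | intermediate
32 | lithium enolate of 31 (O–Li on C12, C11=C12) | CC[Si](CC)(CC)O[C@H]1C[C@@]2(CO[Si](CC)(CC)CC)O[C@@H]2CC/C(CO[Si](c3ccccc3)(c3ccccc3)C(C)(C)C)=C\[C@H]2OC(O[Li])=C[C@H]12 | intermediate (not isolated)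
33 | (1R,4E,6R,7S,8S,10S)-15-(tert-butyldiphenylsilyloxy)-13-(dimethylamino)-1,10-epoxy-8,14-bis(triethylsilyloxy)germacr-4-en-12,6-olide (C11 epimers) | CC[Si](CC)(CC)O[C@H]1C[C@@]2(CO[Si](CC)(CC)CC)O[C@@H]2CC/C(CO[Si](c3ccccc3)(c3ccccc3)C(C)(C)C)=C\[C@H]2OC(=O)C(CN(C)C)[C@H]12 | intermediate
34 | 13-(trimethylammonio) iodide of 33 | CC[Si](CC)(CC)O[C@H]1C[C@@]2(CO[Si](CC)(CC)CC)O[C@@H]2CC/C(CO[Si](c3ccccc3)(c3ccccc3)C(C)(C)C)=C\[C@H]2OC(=O)C(C[N+](C)(C)C)[C@H]12.[I-] | intermediate (not isolated)
35 | (1R,4E,6R,7S,8S,10S)-15-(tert-butyldiphenylsilyloxy)-1,10-epoxy-8,14-bis(triethylsilyloxy)germacra-4,11(13)-dien-12,6-olide | CC[Si](CC)(CC)O[C@H]1C[C@@]2(CO[Si](CC)(CC)CC)O[C@@H]2CC/C(CO[Si](c3ccccc3)(c3ccccc3)C(C)(C)C)=C\[C@H]2OC(=O)C(=C)[C@H]12 | intermediate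
36 | (1R,4E,6R,7R,8S,10S)-15-(tert-butyldiphenylsilyloxy)-1,10-epoxy-8,14-dihydroxygermacra-4,11(13)-dien-12,6-olide | O[C@H]1C[C@@]2(CO)O[C@@H]2CC/C(CO[Si](c3ccccc3)(c3ccccc3)C(C)(C)C)=C\[C@H]2OC(=O)C(=C)[C@H]12 | intermediate
37 | (1R,4E,6R,7R,8S,10S)-14-acetoxy-15-(tert-butyldiphenylsilyloxy)-1,10-epoxy-8-hydroxygermacra-4,11(13)-dien-12,6-olide | O[C@H]1C[C@@]2(COC(C)=O)O[C@@H]2CC/C(CO[Si](c3ccccc3)(c3ccccc3)C(C)(C)C)=C\[C@H]2OC(=O)C(=C)[C@H]12 | intermediate
38 | (1R,4E,6R,7R,8S,10S)-14-acetoxy-15-(tert-butyldiphenylsilyloxy)-1,10-epoxy-8-(2-methylprop-2-enoyloxy)germacra-4,11(13)-dien-12,6-olide | C=C(C)C(=O)O[C@H]1C[C@@]2(COC(C)=O)O[C@@H]2CC/C(CO[Si](c3ccccc3)(c3ccccc3)C(C)(C)C)=C\[C@H]2OC(=O)C(=C)[C@H]12 | intermediate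
39 | (1R,4E,6R,7R,8S,10S)-14-acetoxy-1,10-epoxy-15-hydroxy-8-(2-methylprop-2-enoyloxy)germacra-4,11(13)-dien-12,6-olide | C=C(C)C(=O)O[C@H]1C[C@@]2(COC(C)=O)O[C@@H]2CC/C(CO)=C\[C@H]2OC(=O)C(=C)[C@H]12 | target

## Step count and weak points

Total step count: 22. Longest linear sequence: 20 steps (steps 1–3, 5–10 and 12–22, from propargyl alcohol).

**Step 16 (key step).** The most likely failure is attack on the wrong face of the C6 aldehyde. The Felkin preference set by C7 is not reinforced by the silyloxy group on C8 and has to be carried by the ring-forming conformation; intermolecular coupling is the second risk if dilution is insufficient. Fallback: correct C6 by inversion instead of relying on substrate control. Setting out from 28, a closure that favours the C6 epimer should give the cis-lactone, (1R,4E,6S,7S,8S,10S)-15-(tert-butyldiphenylsilyloxy)-1,10-epoxy-8,14-bis(triethylsilyloxy)germacr-4-en-12,6-olide F1. LiOH in aqueous THF opens it to the (6S)-hydroxy acid F2. A Mitsunobu lactonisation (PPh3, diisopropyl azodicarboxylate) then lets the carboxylate displace the activated C6 oxygen with inversion, which returns the route to 31.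

**Step 2.** The most likely failure is loss of regiocontrol in the carbocupration. If the propargylic oxygen still guides copper to the inner carbon, the adduct eliminates to an allene and the branched iodoalkene is lost. Fallback: build the same iodoalkene by elimination chemistry. Setting out from 1 and 3 (through 4), CuI-catalysed addition of Grignard reagent 4 to propargyl alcohol 1 places the alkyl group on the inner carbon through the magnesium alkoxide chelate and, after protonation, gives 2-[2-(1,3-dioxolan-2-yl)ethyl]prop-2-en-1-ol F3. MnO2 oxidises it to the 2-substituted acrolein F4. Br2 gives the 2,3-dibromo aldehyde F5, and Et3N eliminates HBr to the (2E)-3-bromo enal F6, in which bromine lies anti to the carbonyl and therefore cis to the chain. NaBH4 with CeCl3 gives the bromo allylic alcohol F7, and TBDPSCl gives the silyl ether F8. CuI-catalysed bromide–iodide exchange (NaI, N,N'-dimethylethylenediamine, dioxane, heat) proceeds with retention and returns the route to 7.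

**Step 12.** The most likely failure is loss of the adduct before it is silylated: the free C8 hydroxyl can close onto the C12 methyl ester, and the β,γ-epoxy aldehyde can open by enolisation if free amine is present. Fallback: carry C12 through the aldol as an alkene, which cannot lactonise. Setting out from 20 and 19, oxazolidinone 20 is acylated with pent-4-enoyl chloride to the imide F9. The same boron aldol with 19 gives the syn adduct F10, and TESOTf gives its silyl ether F11. OsO4 with N-methylmorpholine N-oxide dihydroxylates the new terminal alkene to diol F12, NaIO4 gives the C12 aldehyde F13, and NaClO2 with NaH2PO4 and 2-methylbut-2-ene gives the acid F14. Me3SiCHN2 then forms the methyl ester, which returns the route to 26.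

**Step 15.** The most likely failure is incomplete discrimination by the hydride: attack on the C12 methyl ester, or over-reduction at C6 to the alcohol, which would lactonise. Fallback: use an acid chloride, which is reduced far more selectively. Setting out from 27, silver-assisted hydrolysis (AgNO3, H2O, THF) gives the C6 carboxylic acid F15. 1-Chloro-N,N,2-trimethylprop-1-en-1-amine converts it under neutral conditions into the acid chloride F16. LiAlH(OtBu)3 at −78 °C reduces the acid chloride to the aldehyde without touching the methyl ester, which returns the route to 28.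

**Step 20.** The most likely failure is partial acetylation of the C8 hydroxyl, or diacetylation, because the primary C14 hydroxyl is neopentyl-like and its advantage over the ring alcohol may be smaller than usual. Fallback: unmask the two oxygens one after the other. Setting out from 35, brief treatment with HF·pyridine and pyridine at −20 °C removes the primary TES ether first and gives the 14-hydroxy 8-triethylsilyl ether F17. Ac2O, pyridine and DMAP give the 14-acetate F18, and HF·pyridine at 0 °C then frees O8, which returns the route to 37.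

## Further compounds

F1 | step 16 | (1R,4E,6S,7S,8S,10S)-15-(tert-butyldiphenylsilyloxy)-1,10-epoxy-8,14-bis(triethylsilyloxy)germacr-4-en-12,6-olide (C6 epimer of 31, cis-lactone) | CC[Si](CC)(CC)O[C@H]1C[C@@]2(CO[Si](CC)(CC)CC)O[C@@H]2CC/C(CO[Si](c3ccccc3)(c3ccccc3)C(C)(C)C)=C\[C@@H]2OC(=O)C[C@H]12
F2 | step 16 | (6S)-6-hydroxy seco acid of F1 (C12 carboxylic acid, ten-membered ring intact) | CC[Si](CC)(CC)O[C@H]1C[C@@]2(CO[Si](CC)(CC)CC)O[C@@H]2CC/C(CO[Si](c3ccccc3)(c3ccccc3)C(C)(C)C)=C\[C@H](O)[C@@H]1CC(=O)O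
F3 | step 2 | 2-[2-(1,3-dioxolan-2-yl)ethyl]prop-2-en-1-ol | C=C(CO)CCC1OCCO1
F4 | step 2 | 2-[2-(1,3-dioxolan-2-yl)ethyl]prop-2-enal | C=C(C=O)CCC1OCCO1
F5 | step 2 | 2,3-dibromo-2-[2-(1,3-dioxolan-2-yl)ethyl]propanal (racemic) | O=CC(Br)(CBr)CCC1OCCO1
F6 | step 2 | (2E)-3-bromo-2-[2-(1,3-dioxolan-2-yl)ethyl]prop-2-enal | Br/C=C(/C=O)CCC1OCCO1
F7 | step 2 | (2E)-3-bromo-2-[2-(1,3-dioxolan-2-yl)ethyl]prop-2-en-1-ol | Br/C=C(/CO)CCC1OCCO1
F8 | step 2 | ({(2E)-3-bromo-2-[2-(1,3-dioxolan-2-yl)ethyl]prop-2-en-1-yl}oxy)(tert-butyl)diphenylsilane | Br/C=C(/CO[Si](c1ccccc1)(c1ccccc1)C(C)(C)C)CCC1OCCO1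
F9 | step 12 | (4R)-4-benzyl-3-(pent-4-enoyl)-1,3-oxazolidin-2-one | C=CCCC(=O)N1[C@H](Cc2ccccc2)COC1=O
F10 | step 12 | syn-aldol adduct of F9 and 19 (C7 bears an allyl group, free C8 hydroxyl) | O[C@@H](C[C@@]1(CO[Si](CC)(CC)CC)O[C@@H]1CC/C(CO[Si](c1ccccc1)(c1ccccc1)C(C)(C)C)=C\I)[C@@H](CC=C)C(=O)N1[C@H](Cc2ccccc2)COC1=O
F11 | step 12 | O8-triethylsilyl ether of F10 | CC[Si](CC)(CC)O[C@@H](C[C@@]1(CO[Si](CC)(CC)CC)O[C@@H]1CC/C(CO[Si](c1ccccc1)(c1ccccc1)C(C)(C)C)=C\I)[C@@H](CC=C)C(=O)N1[C@H](Cc2ccccc2)COC1=O
F12 | step 12 | 1,2-diol from the terminal alkene of F11 (both carbinol epimers) | CC[Si](CC)(CC)O[C@@H](C[C@@]1(CO[Si](CC)(CC)CC)O[C@@H]1CC/C(CO[Si](c1ccccc1)(c1ccccc1)C(C)(C)C)=C\I)[C@@H](CC(O)CO)C(=O)N1[C@H](Cc2ccccc2)COC1=O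
F13 | step 12 | C12 aldehyde from F12 | CC[Si](CC)(CC)O[C@@H](C[C@@]1(CO[Si](CC)(CC)CC)O[C@@H]1CC/C(CO[Si](c1ccccc1)(c1ccccc1)C(C)(C)C)=C\I)[C@@H](CC=O)C(=O)N1[C@H](Cc2ccccc2)COC1=O
F14 | step 12 | C12 carboxylic acid corresponding to 26 | CC[Si](CC)(CC)O[C@@H](C[C@@]1(CO[Si](CC)(CC)CC)O[C@@H]1CC/C(CO[Si](c1ccccc1)(c1ccccc1)C(C)(C)C)=C\I)[C@@H](CC(=O)O)C(=O)N1[C@H](Cc2ccccc2)COC1=O
F15 | step 15 | C6 carboxylic acid from 27 (C12 methyl ester kept) | CC[Si](CC)(CC)O[C@@H](C[C@@]1(CO[Si](CC)(CC)CC)O[C@@H]1CC/C(CO[Si](c1ccccc1)(c1ccccc1)C(C)(C)C)=C\I)[C@@H](CC(=O)OC)C(=O)O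
F16 | step 15 | C6 acid chloride from F15 | CC[Si](CC)(CC)O[C@@H](C[C@@]1(CO[Si](CC)(CC)CC)O[C@@H]1CC/C(CO[Si](c1ccccc1)(c1ccccc1)C(C)(C)C)=C\I)[C@@H](CC(=O)OC)C(=O)Cl
F17 | step 20 | (1R,4E,6R,7S,8S,10S)-15-(tert-butyldiphenylsilyloxy)-1,10-epoxy-14-hydroxy-8-(triethylsilyloxy)germacra-4,11(13)-dien-12,6-olide | CC[Si](CC)(CC)O[C@H]1C[C@@]2(CO)O[C@@H]2CC/C(CO[Si](c3ccccc3)(c3ccccc3)C(C)(C)C)=C\[C@H]2OC(=O)C(=C)[C@H]12
F18 | step 20 | (1R,4E,6R,7S,8S,10S)-14-acetoxy-15-(tert-butyldiphenylsilyloxy)-1,10-epoxy-8-(triethylsilyloxy)germacra-4,11(13)-dien-12,6-olide | CC[Si](CC)(CC)O[C@H]1C[C@@]2(COC(C)=O)O[C@@H]2CC/C(CO[Si](c3ccccc3)(c3ccccc3)C(C)(C)C)=C\[C@H]2OC(=O)C(=C)[C@H]12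
A1 | alternative 1 | ten-membered 1(10),4-dien-6-one with free C14 hydroxyl (C8 p-methoxybenzyl ether, C12 and C15 silyl ethers) | O=C1/C=C(CO[Si](c2ccccc2)(c2ccccc2)C(C)(C)C)\CC/C=C(CO)/C[C@H](OCc2ccc(OC)cc2)[C@H]1C(=C)CO[Si](C)(C)C(C)(C)C
A2 | alternative 2 | 8-hydroxy α-methylene 12,6-lactone of the 1(10),4-diene (C14 p-methoxybenzyl ether, C15 silyl ether) | O[C@H]1C/C(COCc2ccc(OC)cc2)=C/CC/C(CO[Si](c2ccccc2)(c2ccccc2)C(C)(C)C)=C\[C@H]2OC(=O)C(=C)[C@H]12
A3 | alternative 3 | ten-membered β-hydroxy ketone (C8 ketone, C10 tertiary alcohol, protected O1, O6, O12, O14, O15) | O=C1C[C@](O)(COCc2ccc(OC)cc2)[C@@H](O[Si](CC)(CC)CC)CC/C(CO[Si](c2ccccc2)(c2ccccc2)C(C)(C)C)=C\[C@@H](O[Si](C)(C)C(C)(C)C)[C@@H]1C(=C)CO[Si](C)(C)C(C)(C)C
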